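**Retrosynthetic overview**

1. The target is the ring-opened form of a 12,6-olide: the C12 acid and C6 hydroxyl come from hydroxide opening of lactone 35, and the C8 ester from Mitsunobu esterification (inversion at C8) of alcohol 26 with side-chain acid 34, made from (R)-3-hydroxy-γ-butyrolactone.
2. Feature carrying the strategy: on the cyclohexane C5–C10 (ring A), C7 bears the 2-carboxyallyl unit C11(=C13)–C12 cis to the C6 oxygen, which is the retron of a 2-(alkoxycarbonyl)allyl metal adding to a C6 aldehyde. One CrCl2 allylation of bromo aldehyde 22 forms C6–C7 and closes ring A, then the C12–O6 γ-lactone (ring B).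
3. A(1,3) strain in the (Z)-allyl unit forces C11 trans to the C8 oxygen during ring closure, so C8 is carried as its β (S) epimer and inverted when the ester is installed; this gives the 7,8-cis target.
4. Bromo aldehyde 22 comes from a Morita–Baylis–Hillman reaction and SN2' bromination at C7 of an α-silyloxy aldehyde, followed by oxidation at C6.
5. C5 and C10 are set by an enantioselective boron Ireland–Claisen rearrangement of ester 10, whose (E)-allylic alcohol comes from carboalumination of a glycidol-derived alkyne.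

Key step: step 16

Remark: elemane numbering is used (ring C5–C10; C14 methyl and C1=C2 vinyl on C10; C4(=C3)C15 on C5; C11(=C13)C12 on C7); β is the ring face of the C14 methyl.
Assumption: the (S,S)-bromoborane is taken to give the (5S,10R) acid 13; both antipodes of the controller are available and the (R,R)-reagent is used if the sense of induction proves opposite.
Remark: numbered intermediates are those generated as a separate stage before the next reagent is added, plus the two organochromium species of the key step; short-lived activated species of single-stage reactions are not numbered.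

**Route**

Step 1
Reactants: 1 4-methyl hydrogen itaconate
Product: 2 methyl 3-(hydroxymethyl)but-3-enoate
Conditions: BH3·SMe2 (1.05 equiv), THF, −10 → 0 °C; MeOH quench
Reagents that add atoms: none
Why: chemoselective borane reduction of a carboxylic acid beside an ester, the acyloxyborane being reduced faster than the ester or the electron-poor alkene; the hydroxy ester is silylated at once to forestall lactonisation.

Step 2
Reactants: 2 methyl 3-(hydroxymethyl)but-3-enoate
Product: 3 methyl 3-{[(tert-butyldimethylsilyl)oxy]methyl}but-3-enoate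
Conditions: TBSCl, imidazole, CH2Cl2, 0 °C → rt
Reagents that add atoms: tert-butyldimethylsilyl chloride, CC(C)(C)[Si](C)(C)Cl
Why: standard silyl ether formation on a primary allylic alcohol.

Step 3
Reactants: 3 methyl 3-{[(tert-butyldimethylsilyl)oxy]methyl}but-3-enoate
Product: 4 3-{[(tert-butyldimethylsilyl)oxy]methyl}but-3-enoic acid
Conditions: LiOH·H2O, THF–H2O, 0 °C; 1 M HCl to pH 4 at 0 °C
Reagents that add atoms: lithium hydroxide, [Li+].[OH-]
Why: ester saponification at 0 °C, where acyl substitution should outrun α-deprotonation so that the 1,1-disubstituted alkene stays out of conjugation.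

Step 4
Reactants: 5 (R)-glycidol
Product: 6 (S)-pent-4-yne-1,2-diol
Conditions: lithium acetylide ethylenediamine complex (LiC≡CH·H2NCH2CH2NH2, 2.5 equiv), DMSO, 0 °C → rt; aq NH4Cl
Reagents that add atoms: lithium acetylide ethylenediamine complex, [Li]C#C.NCCN
Why: SN2 opening of the epoxide at its terminal carbon by acetylide; the carbinol centre (later C8) is not touched, and the degenerate Payne rearrangement of the glycidol alkoxide leads to the same enantiomer.

Step 5
Reactants: 6 (S)-pent-4-yne-1,2-diol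
Product: 7 (S)-4,5-bis(triethylsilyloxy)pent-1-yne
Conditions: TESCl (2.3 equiv), imidazole, CH2Cl2, 0 °C → rt
Reagents that add atoms: triethylsilyl chloride, CC[Si](CC)(CC)Cl
Why: standard bis-silylation; the bulky, non-chelating C8 silyl ether is needed later for facial control in the key step.

Step 6
Reactants: 7 (S)-4,5-bis(triethylsilyloxy)pent-1-yne
Product: 9 (2E,5S)-3-methyl-5,6-bis(triethylsilyloxy)hex-2-en-1-ol, via alkenyldimethylalane 8 (not isolated)
Conditions: Me3Al (3 equiv), Cp2ZrCl2 (0.25 equiv), CH2Cl2, 0 °C → rt; n-BuLi, THF, −78 °C; (CH2O)n, → rt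
Reagents that add atoms: trimethylaluminium, C[Al](C)C; formaldehyde (as paraformaldehyde), C=O
Why: zirconium-catalysed syn-carboalumination (Negishi) puts methyl and aluminium cis on the terminal alkyne, and the alkenylalanate is trapped by formaldehyde with retention, giving the (E)-trisubstituted allylic alcohol.

Step 7
Reactants: 9 (2E,5S)-3-methyl-5,6-bis(triethylsilyloxy)hex-2-en-1-ol; 4 3-{[(tert-butyldimethylsilyl)oxy]methyl}but-3-enoic acid
Product: 10 (2E,5S)-3-methyl-5,6-bis(triethylsilyloxy)hex-2-en-1-yl 3-{[(tert-butyldimethylsilyl)oxy]methyl}but-3-enoate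
Conditions: DCC, DMAP (0.05 equiv), CH2Cl2, 0 °C
Reagents that add atoms: none
Why: Steglich esterification; little DMAP and low temperature should keep the β,γ-unsaturated acyl group from isomerising.

Step 8
Reactants: 10 allylic ester
Product: 13 (2S,3R)-2-[3-(tert-butyldimethylsilyloxy)prop-1-en-2-yl]-3-[(2S)-2,3-bis(triethylsilyloxy)propyl]-3-methylpent-4-enoic acid (5S,8S,10R), via boron ketene acetal 11 (not isolated), via acyloxyborane 12 (not isolated)
Conditions: (4S,5S)-2-bromo-4,5-diphenyl-1,3-bis{[3,5-bis(trifluoromethyl)phenyl]sulfonyl}-1,3,2-diazaborolidine (from the bis-sulfonamide and BBr3, CH2Cl2, volatiles removed; 1.3 equiv), Et3N, toluene–hexane, −78 °C; then −20 → 4 °C; aqueous work-up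
Reagents that add atoms: none
Why: enantioselective boron Ireland–Claisen rearrangement: soft enolisation should give the boron ketene acetal with C4 cis to the allyloxy oxygen, and the [3,3] shift through a chair with the (E)-allyl unit (C9 equatorial, C14 axial) sets C5 and C10 together, the relative configuration from the two double-bond geometries and the absolute one from the C2-symmetric boron controller.

Step 9
Reactants: 13 acid
Product: 14 (2S,3R)-2-[3-(tert-butyldimethylsilyloxy)prop-1-en-2-yl]-3-[(2S)-2,3-bis(triethylsilyloxy)propyl]-3-methylpent-4-en-1-ol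
Conditions: LiAlH4, THF, 0 °C → rt; aqueous NaOH work-up
Reagents that add atoms: none
Why: hydride reduction of the hindered acid to the C6 primary alcohol; silyl ethers and isolated alkenes are inert.

Step 10
Reactants: 14 alcohol
Product: 15 C6 4-methoxybenzyl ether of 14
Conditions: NaH, PMBCl, Bu4NI (cat.), THF–DMF, 0 °C → rt
Reagents that add atoms: 4-methoxybenzyl chloride, COc1ccc(CCl)cc1
Why: Williamson etherification gives a C6 protecting group that can later be removed oxidatively beside the allylic bromide and the silyl ethers.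

Step 11
Reactants: 15 PMB ether
Product: 17 (5S,8S,10R) C7 aldehyde bearing the C8 triethylsilyloxy group, via alkoxysulfonium chloride 16 (not isolated)
Conditions: (COCl)2, DMSO, CH2Cl2, −78 → −30 °C; Et3N, −78 → 0 °C
Reagents that add atoms: none
Why: under Swern conditions a primary triethylsilyl ether is cleaved by the chlorosulfonium salt and oxidised directly, while the secondary TES, the TBS and the PMB ethers are left (known selective oxidation of primary TES ethers).

Step 12
Reactants: 17 α-silyloxy aldehyde; 18 methyl acrylate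
Product: 19 Morita–Baylis–Hillman adduct, methyl 2-methylidene-3-hydroxy ester at C7 (mixture of C7 epimers)
Conditions: DABCO (1 equiv), methyl acrylate (excess), rt
Reagents that add atoms: none
Why: Morita–Baylis–Hillman reaction, for which α-oxygenated aldehydes are among the most reactive partners; the new C7 carbinol forms unselectively and is erased in step 13.

Step 13
Reactants: 19 Morita–Baylis–Hillman adduct
Product: 20 methyl (Z)-2-(bromomethyl)enoate, C6 PMB ether (5S,8S,10R)
Conditions: NBS, Me2S, CH2Cl2, 0 °C → rt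
Reagents that add atoms: N-bromosuccinimide, O=C1CCC(=O)N1Br
Why: the alkoxysulfonium salt is displaced by bromide with allylic transposition (SN2'), which should give the thermodynamically favoured (Z)-bromide with C8 trans to the ester.

Step 14
Reactants: 20 bromide PMB ether
Product: 21 methyl (Z)-2-(bromomethyl)enoate, C6 alcohol
Conditions: DDQ, CH2Cl2–pH 7 buffer, 0 °C
Reagents that add atoms: none
Why: oxidative cleavage of the PMB ether under neutral conditions that the allylic bromide, enoate and silyl ethers tolerate.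

Step 15
Reactants: 21 bromo alcohol
Product: 22 methyl (Z)-2-(bromomethyl)enoate with C6 formyl group (5S,8S,10R)
Conditions: Dess–Martin periodinane, NaHCO3, CH2Cl2, 0 °C → rt; used at once
Reagents that add atoms: none
Why: buffered, non-basic oxidation should give the α-branched β,γ-unsaturated aldehyde without epimerising C5 or moving the C4=C3 alkene into conjugation.

Step 16
Reactants: 22 bromo aldehyde
Product: 25 8β-(triethylsilyloxy)-15-(tert-butyldimethylsilyloxy)-5αH,6βH,7βH-elema-1,3,11(13)-trien-12,6α-olide, via allylchromium dichloride 23 (not isolated), via chromium alkoxide 24 (not isolated)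
Conditions: CrCl2 (5 equiv), THF, rt, slow addition of 22 to 0.005 M; aq NH4Cl
Reagents that add atoms: none
Why: Two CrCl2 (divalent chromium) reduce the C13–Br bond to a σ-allyl trivalent-chromium species, which adds through its γ-carbon C7 to the chromium-bound C6 aldehyde in a closed six-membered chair; the closest known reaction type is the CrCl2 cyclisation of ω-formyl (Z)-2-(bromomethyl)alk-2-enoates to cis-fused α-methylene-γ-lactones. Ring A closes by 6-exo-trig attack on the carbonyl with allylic transposition, which unveils C11=C13, and ring B closes by 5-exo-trig attack of the C6 chromium alkoxide on the C12 methyl ester. C7 is set by A(1,3) strain in the (Z)-trisubstituted allyl unit: H8 eclipses the C11–C13 side, the C9 tether lies on the attacked face and the bulky C8 silyloxy group on the other, so C11 ends trans to O8, that is α when O8 is β. C6 is set by the chair: with C8 cis to C13 the C8 substituent is axial in the six-membered transition state and the aldehyde substituent C5 equatorial, which makes the fusion cis and places O6 on the same α face as C11. The step needs γ- over α-attack and retention of the (Z)-allyl geometry, both secured by the C11 ester (the isomer with C8 trans to the ester is also the thermodynamic one), ring closure over dimerisation, secured by high dilution, and an intact C5 centre, secured by the non-basic medium. Because this control makes the 7,8 relation trans, the precursor carries the 8β-silyloxy group and C8 is inverted in step 21.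

Step 17
Reactants: 25 silyl-protected lactone
Product: 26 8β-hydroxy-15-(tert-butyldimethylsilyloxy)-5αH,6βH,7βH-elema-1,3,11(13)-trien-12,6α-olide
Conditions: PPTS, MeOH–CH2Cl2, 0 °C
Reagents that add atoms: none
Why: acid-catalysed methanolysis removes the secondary TES ether much faster than the primary TBS ether, and the lactone is inert.

Step 18
Reactants: 27 (R)-3-hydroxy-γ-butyrolactone
Product: 29 (3R,4R)-3-[(dimethylamino)methyl]-4-hydroxyoxolan-2-one (trans), via dilithium alkoxide enolate 28 (not isolated)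
Conditions: LiN(iPr)2 (2.2 equiv, from iPr2NH and n-BuLi), THF, −78 → −40 °C; Me2N=CH2 I, −78 °C → rt; aq NH4Cl
Reagents that add atoms: N,N-dimethylmethyleneiminium iodide (Eschenmoser's salt), C=[N+](C)C.[I-]
Why: Fráter–Seebach-type dianion (the alkoxide cannot β-eliminate) undergoes Mannich aminomethylation anti to the alkoxide; the carbinol centre is untouched and the new C3 centre disappears in step 19.

Step 19
Reactants: 29 Mannich base
Product: 31 (R)-4-hydroxy-3-methylideneoxolan-2-one, via trimethylammonium iodide 30 (not isolated)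
Conditions: MeI, MeOH, rt; then NaHCO3, CH2Cl2–H2O, rt
Reagents that add atoms: none
Why: quaternisation and E1cB loss of trimethylamine is the standard α-methylenation of lactones and leaves the carbinol centre untouched.

Step 20
Reactants: 31 (R)-4-hydroxy-3-methylideneoxolan-2-one
Product: 34 (R)-3,4-bis(tert-butyldimethylsilyloxy)-2-methylidenebutanoic acid, via lithium dihydroxy carboxylate 32 (not isolated), via tris-silylated ester 33 (not isolated)
Conditions: LiOH (1.05 equiv), THF–H2O, 0 °C, concentrate; TBSCl (3.5 equiv), imidazole, DMF, rt; K2CO3, MeOH–THF–H2O, rt; aq KHSO4 to pH 4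
Reagents that add atoms: lithium hydroxide, [Li+].[OH-]; tert-butyldimethylsilyl chloride, CC(C)(C)[Si](C)(C)Cl
Why: hydroxide opens the lactone to a carboxylate that cannot relactonise, and persilylation followed by selective cleavage of the labile silyl ester leaves the bis-silylated acid with C3' unchanged.

Step 21
Reactants: 26 8β-hydroxy lactone; 34 side-chain acid
Product: 35 8α-[(R)-3,4-bis(tert-butyldimethylsilyloxy)-2-methylidenebutanoyloxy]-15-(tert-butyldimethylsilyloxy)-5αH,6βH,7βH-elema-1,3,11(13)-trien-12,6α-olide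
Conditions: PPh3, DIAD, toluene, 0 °C → rt (betaine pre-formed)
Reagents that add atoms: none
Why: Mitsunobu esterification, in which the C8 oxyphosphonium is displaced by the carboxylate in an SN2 reaction with inversion, turning 8β-OH into the 8α-ester cis to C11.

Step 22
Reactants: 35 acylated lactone
Product: 36 8α-[(R)-3,4-bis(tert-butyldimethylsilyloxy)-2-methylidenebutanoyloxy]-15-(tert-butyldimethylsilyloxy)-6α-hydroxy-5αH,7βH-elema-1,3,11(13)-trien-12-oic acid
Conditions: LiOH (1.2 equiv), THF–H2O, 0 °C; 0.1 M HCl to pH 5 at 0 °C, cold extraction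
Reagents that add atoms: lithium hydroxide, [Li+].[OH-]
Why: hydroxide should attack the cis-fused γ-lactone much faster than the hindered α-branched acrylate ester at C8, and the side-chain diol stays silylated so that no 4'-alkoxide can lactonise onto that ester; the γ-hydroxy acid is isolated by careful acidification.

Step 23
Reactants: 36 silylated hydroxy acid
Product: 37 8α-[(R)-3,4-dihydroxy-2-methylidenebutanoyloxy]-6α,15-dihydroxy-5αH,7βH-elema-1,3,11(13)-trien-12-oic acid (target)
Conditions: HF·pyridine, pyridine, THF, 0 °C → rt; Me3SiOMe quench, evaporation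
Reagents that add atoms: none
Why: fluoride cleaves the three TBS ethers under buffered, mildly acidic conditions, in which neither relactonisation of the γ-hydroxy acid nor cyclisation of the 3,4-dihydroxy ester should be fast.

**Compound list**

1 | 4-methyl hydrogen itaconate (4-methoxy-2-methylidene-4-oxobutanoic acid) | COC(=O)CC(=C)C(=O)O | starting material
2 | methyl 3-(hydroxymethyl)but-3-enoate | COC(=O)CC(=C)CO | intermediate
3 | methyl 3-{[(tert-butyldimethylsilyl)oxy]methyl}but-3-enoate | COC(=O)CC(=C)CO[Si](C)(C)C(C)(C)C | intermediate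
4 | 3-{[(tert-butyldimethylsilyl)oxy]methyl}but-3-enoic acid | OC(=O)CC(=C)CO[Si](C)(C)C(C)(C)C | intermediate
5 | (R)-glycidol | OC[C@@H]1CO1 | starting material
6 | (S)-pent-4-yne-1,2-diol | C#CC[C@H](O)CO | intermediate
7 | (S)-4,5-bis(triethylsilyloxy)pent-1-yne | C#CC[C@H](O[Si](CC)(CC)CC)CO[Si](CC)(CC)CC | intermediate
8 | dimethyl[(1E,4S)-2-methyl-4,5-bis(triethylsilyloxy)pent-1-en-1-yl]alane | C[Al](C)/C=C(\C)C[C@H](O[Si](CC)(CC)CC)CO[Si](CC)(CC)CC | intermediate (not isolated)
9 | (2E,5S)-3-methyl-5,6-bis(triethylsilyloxy)hex-2-en-1-ol | OC/C=C(\C)C[C@H](O[Si](CC)(CC)CC)CO[Si](CC)(CC)CC | intermediate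
10 | (2E,5S)-3-methyl-5,6-bis(triethylsilyloxy)hex-2-en-1-yl 3-{[(tert-butyldimethylsilyl)oxy]methyl}but-3-enoate | C=C(CO[Si](C)(C)C(C)(C)C)CC(=O)OC/C=C(\C)C[C@H](O[Si](CC)(CC)CC)CO[Si](CC)(CC)CC | intermediate
11 | boron ketene acetal of 10 (C4 cis to the allyloxy oxygen; boron in the (4S,5S)-diazaborolidine) | C=C(CO[Si](C)(C)C(C)(C)C)/C=C(/OB1N(S(=O)(=O)c2cc(C(F)(F)F)cc(C(F)(F)F)c2)[C@@H](c2ccccc2)[C@H](c2ccccc2)N1S(=O)(=O)c1cc(C(F)(F)F)cc(C(F)(F)F)c1)OC/C=C(\C)C[C@H](O[Si](CC)(CC)CC)CO[Si](CC)(CC)CC | intermediate (not isolated)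
12 | (4S,5S)-diazaborolidin-2-yl ester of acid 13 | C=C[C@@]([C@H](C(=O)OB1N(S(=O)(=O)c2cc(C(F)(F)F)cc(C(F)(F)F)c2)[C@@H](c2ccccc2)[C@H](c2ccccc2)N1S(=O)(=O)c1cc(C(F)(F)F)cc(C(F)(F)F)c1)C(=C)CO[Si](C)(C)C(C)(C)C)(C)C[C@H](O[Si](CC)(CC)CC)CO[Si](CC)(CC)CC | intermediate (not isolated)
13 | (2S,3R)-2-[3-(tert-butyldimethylsilyloxy)prop-1-en-2-yl]-3-[(2S)-2,3-bis(triethylsilyloxy)propyl]-3-methylpent-4-enoic acid | C=C[C@@]([C@H](C(=O)O)C(=C)CO[Si](C)(C)C(C)(C)C)(C)C[C@H](O[Si](CC)(CC)CC)CO[Si](CC)(CC)CC | intermediate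
14 | (2S,3R)-2-[3-(tert-butyldimethylsilyloxy)prop-1-en-2-yl]-3-[(2S)-2,3-bis(triethylsilyloxy)propyl]-3-methylpent-4-en-1-ol | C=C[C@@]([C@H](CO)C(=C)CO[Si](C)(C)C(C)(C)C)(C)C[C@H](O[Si](CC)(CC)CC)CO[Si](CC)(CC)CC | intermediate
15 | C6 4-methoxybenzyl ether of 14 | C=C[C@@]([C@H](COCc1ccc(OC)cc1)C(=C)CO[Si](C)(C)C(C)(C)C)(C)C[C@H](O[Si](CC)(CC)CC)CO[Si](CC)(CC)CC | intermediate
16 | C7 alkoxydimethylsulfonium chloride derived from 15 | C=C[C@@]([C@H](COCc1ccc(OC)cc1)C(=C)CO[Si](C)(C)C(C)(C)C)(C)C[C@H](O[Si](CC)(CC)CC)CO[S+](C)C.[Cl-] | intermediate (not isolated)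
17 | (5S,8S,10R) C7 aldehyde with C8 triethylsilyloxy, C6 PMB ether, C15 TBS ether | C=C[C@@]([C@H](COCc1ccc(OC)cc1)C(=C)CO[Si](C)(C)C(C)(C)C)(C)C[C@H](O[Si](CC)(CC)CC)C=O | intermediate
18 | methyl acrylate | C=CC(=O)OC | starting material
19 | Morita–Baylis–Hillman adduct (C7 epimers; 5S,8S,10R) | C=C[C@@]([C@H](COCc1ccc(OC)cc1)C(=C)CO[Si](C)(C)C(C)(C)C)(C)C[C@H](O[Si](CC)(CC)CC)C(O)C(=C)C(=O)OC | intermediate
20 | methyl (Z)-2-(bromomethyl)enoate, C6 PMB ether (5S,8S,10R) | C=C[C@@]([C@H](COCc1ccc(OC)cc1)C(=C)CO[Si](C)(C)C(C)(C)C)(C)C[C@H](O[Si](CC)(CC)CC)/C=C(\CBr)C(=O)OC | intermediate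
21 | methyl (Z)-2-(bromomethyl)enoate, C6 alcohol (5S,8S,10R) | C=C[C@@]([C@H](CO)C(=C)CO[Si](C)(C)C(C)(C)C)(C)C[C@H](O[Si](CC)(CC)CC)/C=C(\CBr)C(=O)OC | intermediate
22 | methyl (Z)-2-(bromomethyl)enoate with C6 formyl group (5S,8S,10R) | C=C[C@@]([C@H](C=O)C(=C)CO[Si](C)(C)C(C)(C)C)(C)C[C@H](O[Si](CC)(CC)CC)/C=C(\CBr)C(=O)OC | intermediate
23 | (Z)-allylchromium dichloride (trivalent chromium on C13) | C=C[C@@]([C@H](C=O)C(=C)CO[Si](C)(C)C(C)(C)C)(C)C[C@H](O[Si](CC)(CC)CC)/C=C(\C[Cr](Cl)Cl)C(=O)OC | intermediate (not isolated)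
24 | chromium alkoxide of the cyclised hydroxy ester (6α-OCrCl2, 7α-C11, 8β-OTES) | C=C[C@@]1(C)C[C@H](O[Si](CC)(CC)CC)[C@@H](C(=C)C(=O)OC)[C@@H](O[Cr](Cl)Cl)[C@@H]1C(=C)CO[Si](C)(C)C(C)(C)C | intermediate (not isolated)
25 | 8β-(triethylsilyloxy)-15-(tert-butyldimethylsilyloxy)-5αH,6βH,7βH-elema-1,3,11(13)-trien-12,6α-olide | C=C[C@@]1(C)C[C@H](O[Si](CC)(CC)CC)[C@@H](C(=C)C(=O)O2)[C@@H]2[C@@H]1C(=C)CO[Si](C)(C)C(C)(C)C | intermediate
26 | 8β-hydroxy-15-(tert-butyldimethylsilyloxy)-5αH,6βH,7βH-elema-1,3,11(13)-trien-12,6α-olide | C=C[C@@]1(C)C[C@H](O)[C@@H](C(=C)C(=O)O2)[C@@H]2[C@@H]1C(=C)CO[Si](C)(C)C(C)(C)C | intermediate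
27 | (R)-3-hydroxy-γ-butyrolactone [(R)-4-hydroxyoxolan-2-one] | O=C1C[C@@H](O)CO1 | starting material
28 | dilithium alkoxide enolate of 27 | [Li]O[C@H]1COC(O[Li])=C1 | intermediate (not isolated)
29 | (3R,4R)-3-[(dimethylamino)methyl]-4-hydroxyoxolan-2-one | O=C1[C@H](CN(C)C)[C@@H](O)CO1 | intermediate
30 | trimethylammonium iodide of 29 | O=C1[C@H](C[N+](C)(C)C)[C@@H](O)CO1.[I-] | intermediate (not isolated)
31 | (R)-4-hydroxy-3-methylideneoxolan-2-one | O=C1C(=C)[C@@H](O)CO1 | intermediate
32 | lithium (R)-3,4-dihydroxy-2-methylidenebutanoate | [Li+].[O-]C(=O)C(=C)[C@@H](O)CO | intermediate (not isolated)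
33 | tert-butyldimethylsilyl (R)-3,4-bis(tert-butyldimethylsilyloxy)-2-methylidenebutanoate | C=C([C@@H](O[Si](C)(C)C(C)(C)C)CO[Si](C)(C)C(C)(C)C)C(=O)O[Si](C)(C)C(C)(C)C | intermediate (not isolated)
34 | (R)-3,4-bis(tert-butyldimethylsilyloxy)-2-methylidenebutanoic acid | C=C([C@@H](O[Si](C)(C)C(C)(C)C)CO[Si](C)(C)C(C)(C)C)C(=O)O | intermediate
35 | 8α-[(R)-3,4-bis(tert-butyldimethylsilyloxy)-2-methylidenebutanoyloxy]-15-(tert-butyldimethylsilyloxy)-5αH,6βH,7βH-elema-1,3,11(13)-trien-12,6α-olide | C=C[C@@]1(C)C[C@@H](OC(=O)C(=C)[C@@H](O[Si](C)(C)C(C)(C)C)CO[Si](C)(C)C(C)(C)C)[C@@H](C(=C)C(=O)O2)[C@@H]2[C@@H]1C(=C)CO[Si](C)(C)C(C)(C)C | intermediate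
36 | 8α-[(R)-3,4-bis(tert-butyldimethylsilyloxy)-2-methylidenebutanoyloxy]-15-(tert-butyldimethylsilyloxy)-6α-hydroxy-5αH,7βH-elema-1,3,11(13)-trien-12-oic acid | C=C[C@@]1(C)C[C@@H](OC(=O)C(=C)[C@@H](O[Si](C)(C)C(C)(C)C)CO[Si](C)(C)C(C)(C)C)[C@@H](C(=C)C(=O)O)[C@@H](O)[C@@H]1C(=C)CO[Si](C)(C)C(C)(C)C | intermediate
37 | 8α-[(R)-3,4-dihydroxy-2-methylidenebutanoyloxy]-6α,15-dihydroxy-5αH,7βH-elema-1,3,11(13)-trien-12-oic acid | C=C[C@@]1(C)C[C@@H](OC(=O)C(=C)[C@@H](O)CO)[C@@H](C(=C)C(=O)O)[C@@H](O)[C@@H]1C(=C)CO | target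

**Step count and risks**

Total step count: 23. Longest linear sequence: 17 steps (steps 4–17 and 21–23, from (R)-glycidol).

Steps most likely to fail:

1. Step 16 (key step). The chair that delivers the wanted isomer carries the C5 substituent pseudo-axial and O6 syn to the C10 vinyl group. If this is too costly, the allylchromium may lose its (Z) geometry and close through a trans-fused array, or couple intermolecularly; the aldehyde may also epimerise at C5 before it is trapped. Fallback: the ring is closed through an open, Lewis-acid-promoted transition state instead of the chromium chair. Setting out from 21, the allylic bromide is stannylated with (Bu3Sn)2 and Pd2(dba)3 (zerovalent palladium) in THF to the allylstannane alcohol F1. Buffered Dess–Martin oxidation gives the stannyl aldehyde F2. BF3·OEt2 in CH2Cl2 at −78 °C effects the intramolecular allylstannane–aldehyde addition, with C7 still under A(1,3) control, and should give the cyclised hydroxy ester F3. F3 lactonises with catalytic PPTS, and the route is rejoined at 25.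

2. Step 21. Displacement at the hindered C8 oxyphosphonium may be slower than elimination towards C9 or acyl transfer with retention, and the phosphine may add to the methylene lactone. Fallback: sulfonate displacement replaces the redox condensation. Setting out from 26, Tf2O and pyridine in CH2Cl2 at −20 °C give the 8β-triflate F4. F4 is displaced with inversion by the caesium carboxylate of 34 (from Cs2CO3) with 18-crown-6 in toluene at rt, and the route is rejoined at 35.

3. Step 22. Hydroxide may also hydrolyse the C8 ester, add in conjugate fashion, or promote acyl migration to O6, and the γ-hydroxy acid may relactonise on acidification. Fallback: the lactone is opened before any ester sits on C8, and the acid is carried as an allyl ester. Setting out from 25, LiOH in THF–H2O opens the lactone and the lithium carboxylate is alkylated with allyl bromide in DMF to the allyl ester F5. Allyl chloroformate and pyridine cap O6 as the allyl carbonate F6. PPTS in MeOH removes the C8 silyl group to give alcohol F7. Mitsunobu esterification with 34 gives the 8α-ester F8. Pd(PPh3)4 (zerovalent palladium) with N-methylaniline removes both allyl groups under neutral conditions, and the route is rejoined at 36.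

Further compounds
F1 | step 16 | methyl (Z)-2-[(tributylstannyl)methyl]enoate, C6 alcohol (5S,8S,10R) | C=C[C@@]([C@H](CO)C(=C)CO[Si](C)(C)C(C)(C)C)(C)C[C@H](O[Si](CC)(CC)CC)/C=C(\C[Sn](CCCC)(CCCC)CCCC)C(=O)OC
F2 | step 16 | methyl (Z)-2-[(tributylstannyl)methyl]enoate with C6 formyl group (5S,8S,10R) | C=C[C@@]([C@H](C=O)C(=C)CO[Si](C)(C)C(C)(C)C)(C)C[C@H](O[Si](CC)(CC)CC)/C=C(\C[Sn](CCCC)(CCCC)CCCC)C(=O)OC
F3 | step 16 | methyl 8β-(triethylsilyloxy)-15-(tert-butyldimethylsilyloxy)-6α-hydroxy-5αH,7βH-elema-1,3,11(13)-trien-12-oate | C=C[C@@]1(C)C[C@H](O[Si](CC)(CC)CC)[C@@H](C(=C)C(=O)OC)[C@@H](O)[C@@H]1C(=C)CO[Si](C)(C)C(C)(C)C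
F4 | step 21 | 8β-(trifluoromethanesulfonyloxy)-15-(tert-butyldimethylsilyloxy)-5αH,6βH,7βH-elema-1,3,11(13)-trien-12,6α-olide | C=C[C@@]1(C)C[C@H](OS(=O)(=O)C(F)(F)F)[C@@H](C(=C)C(=O)O2)[C@@H]2[C@@H]1C(=C)CO[Si](C)(C)C(C)(C)C
F5 | step 22 | allyl 8β-(triethylsilyloxy)-15-(tert-butyldimethylsilyloxy)-6α-hydroxy-5αH,7βH-elema-1,3,11(13)-trien-12-oate | C=C[C@@]1(C)C[C@H](O[Si](CC)(CC)CC)[C@@H](C(=C)C(=O)OCC=C)[C@@H](O)[C@@H]1C(=C)CO[Si](C)(C)C(C)(C)C
F6 | step 22 | 6α-O-allyloxycarbonyl derivative of F5 | C=C[C@@]1(C)C[C@H](O[Si](CC)(CC)CC)[C@@H](C(=C)C(=O)OCC=C)[C@@H](OC(=O)OCC=C)[C@@H]1C(=C)CO[Si](C)(C)C(C)(C)C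
F7 | step 22 | 8β-hydroxy compound from F6 | C=C[C@@]1(C)C[C@H](O)[C@@H](C(=C)C(=O)OCC=C)[C@@H](OC(=O)OCC=C)[C@@H]1C(=C)CO[Si](C)(C)C(C)(C)C
F8 | step 22 | 8α-[(R)-3,4-bis(tert-butyldimethylsilyloxy)-2-methylidenebutanoyloxy] allyl ester allyl carbonate | C=C[C@@]1(C)C[C@@H](OC(=O)C(=C)[C@@H](O[Si](C)(C)C(C)(C)C)CO[Si](C)(C)C(C)(C)C)[C@@H](C(=C)C(=O)OCC=C)[C@@H](OC(=O)OCC=C)[C@@H]1C(=C)CO[Si](C)(C)C(C)(C)C
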